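**Plan**

1. The target (C36H42N2) is the head-to-head [4+2] dimer of one achiral diene, 5-[(1E)-3-methylbuta-1,3-dien-1-yl]-3-(2-methylbut-3-en-2-yl)-1H-indole (9). The enabling feature is the cyclohexene: C1 (H, indol-5-yl), C2=C3 (methyl on C3), C4H2, C5H2 and quaternary C6 (methyl, E-2-(indol-5-yl)ethenyl arm). C1–C4 are the diene of one molecule of 9, C5–C6 the terminal CH2=C(CH3) of a second, whose ArCH=CH stays as the arm on C6.
2. Retrosynthesis cuts C1–C6 and C4–C5 (retro-Diels–Alder), then the indole C5–dienyl bond (Suzuki–Miyaura), then the indole C3–C(CH3)2 bond (allylic substitution).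
3. Forward: both indole rings are bought as 5-bromo-1H-indole; C3 reverse prenylation, C5 dienylation, and the cyclohexene, the only ring made, is closed last by dimerisation of 9.
4. Stereochemistry: the E double bond comes from syn-hydroboration of an enyne and is kept; the cis relation of the C1 and C6 arms comes from the endo mode; the absolute configuration (1R,6R) comes from the chiral counter-anion in a radical-cation Diels–Alder reaction.

Key step: step 5

Remark: transient species of catalytic cycles (radical cations in step 5, allyl-iridium and organopalladium species) are described but not numbered. IDPi is the anion of a BINOL-derived N-triflyl imidodiphosphorimidate with 3,3'-aryl groups. Its sense of induction in step 5 cannot be derived from a model, so the enantiomer that gives (1R,6R)-10 is fixed in a first screen.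

Step 1
Reactants: 1 2-methylbut-3-en-2-ol
Product: 3 tert-butyl (2-methylbut-3-en-2-yl) carbonate, via lithium 2-methylbut-3-en-2-olate 2 (not isolated)
Conditions: n-BuLi, THF, 0 °C; then Boc2O, 0 °C to rt
Reagents that add atoms: di-tert-butyl dicarbonate (Boc2O), CC(C)(C)OC(=O)OC(=O)OC(C)(C)C; n-butyllithium, [Li]CCCC (its lithium is held in 2 only)
Why: O-acylation of a lithium tert-alkoxide with Boc2O (carbonate formation) is reliable for hindered tertiary allylic alcohols and gives the ionisable leaving group needed in step 2; no stereocentre is involved.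

Step 2
Reactants: 4 5-bromo-1H-indole; 3 tert-butyl (2-methylbut-3-en-2-yl) carbonate
Product: 6 5-bromo-3-(2-methylbut-3-en-2-yl)-1H-indole, via potassium (5-bromoindol-1-yl)triethylborate 5 (not isolated)
Conditions: KOtBu, Et3B, THF, 0 °C to rt; then 3, [Ir(cod)Cl]2 (2.5 mol %), O,O'-(1,1'-binaphthyl-2,2'-diyl) N,N-bis(1-phenylethyl)phosphoramidite (5 mol %, either enantiomer), THF, rt
Reagents that add atoms: triethylborane, CCB(CC)CC; potassium tert-butoxide, CC(C)(C)[O-].[K+] (boron, ethyl groups and potassium are held in 5 only)
Why: Iridium-catalysed branched-selective allylic substitution (reverse prenylation of an indole at C3): ionisation of 3 gives a 1,1-dimethylallyl-iridium complex that is attacked at its substituted terminus by C3 of the N-boron ate complex 5, in which boron blocks nitrogen, and proton shift restores the 1H-indole; the aryl bromide and the new hindered vinyl group do not react, a second C3 alkylation would need two adjacent quaternary carbons, and no stereocentre is formed.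

Step 3
Reactants: 7 2-methylbut-1-en-3-yne
Product: 8 4,4,5,5-tetramethyl-2-[(1E)-3-methylbuta-1,3-dien-1-yl]-1,3,2-dioxaborolane
Conditions: pinacolborane, Cp2Zr(H)Cl (5 mol %), Et3N (10 mol %), neat, sealed tube, 40 °C
Reagents that add atoms: pinacolborane, CC1(C)OBOC1(C)C
Why: Zirconium-catalysed hydroboration of a terminal alkyne with pinacolborane adds H and B syn and anti-Markovnikov to the C≡C bond in preference to the 1,1-disubstituted C=C bond, which fixes the E geometry of the later aryl–CH=CH unit.

Step 4
Reactants: 6 5-bromo-3-(2-methylbut-3-en-2-yl)-1H-indole; 8 4,4,5,5-tetramethyl-2-[(1E)-3-methylbuta-1,3-dien-1-yl]-1,3,2-dioxaborolane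
Product: 9 5-[(1E)-3-methylbuta-1,3-dien-1-yl]-3-(2-methylbut-3-en-2-yl)-1H-indole
Conditions: Pd(OAc)2 (3 mol %), SPhos (6 mol %), K3PO4, BHT (1 mol %), THF/H2O (10:1), 40 °C, dark
Reagents that add atoms: none
Why: Suzuki–Miyaura coupling of an aryl bromide with an alkenylboronate keeps the E geometry; the electron-rich biarylphosphine lets the electron-rich bromoindole react at 40 °C, below the temperature of thermal diene dimerisation, and the free N–H and the hindered vinyl group are tolerated.

Step 5
Reactants: 9 5-[(1E)-3-methylbuta-1,3-dien-1-yl]-3-(2-methylbut-3-en-2-yl)-1H-indole (two molecules)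
Product: 10 5-[(1R,6R)-3,6-dimethyl-6-{(E)-2-[3-(2-methylbut-3-en-2-yl)-1H-indol-5-yl]ethenyl}cyclohex-2-en-1-yl]-3-(2-methylbut-3-en-2-yl)-1H-indole
Conditions: [2,4,6-tris(4-methoxyphenyl)pyrylium][IDPi] (5 mol %, the enantiomer that gives (1R,6R)-10), CH2Cl2/PhMe (1:1), 0.3 M, −60 °C, 455 nm LEDs, argon
Reagents that add atoms: none
Why: Proposed new method: the photoexcited pyrylium cation should remove one electron from the 5-dienylindole π system of 9 (a vinylogous p-aminostyrene, the most easily oxidised part), the radical cation stays paired with the only anion present, the confined chiral IDPi anion (weakly basic, so the acidified N–H is hydrogen-bonded but not deprotonated), and adds to a second, neutral molecule of 9 in an asynchronous [4+2] cycloaddition in which the bond between the two unsubstituted CH2 termini (C4–C5 of the new ring) leads and the bond between the aryl-bearing diene terminus and the methyl-bearing carbon (C1–C6) follows, after which electron return from the reduced catalyst or from another molecule of 9 (chain transfer) releases neutral 10. The closest known reaction types are the radical-cation Diels–Alder reaction of electron-rich styrenes with dienes and the radical-cation cyclodimerisation of conjugated dienes under aminium-salt or photoredox initiation, together with counteranion-directed enantioselective radical-cation cycloadditions of styrenes; a homodimerisation of an aryl diene that creates a quaternary stereocentre under such control has not been shown. The cyclohexene is closed intermolecularly in the (4+2) mode, one molecule giving C1 to C4 from its s-cis diene and the other C5 and C6 from its terminal CH2=C(CH3) unit, while both indole rings and both 2-methylbut-3-en-2-yl groups are spectators. C1 and C6 are formed in the same event: their cis relation (indolyl at C1 and the indolylethenyl arm at C6 on one face, the C6 methyl on the other) follows from the endo orientation of the conjugating styryl arm under the diene with both E double bonds conserved, and their absolute configuration (1R,6R) is imposed by the chiral anion, whose enantiomer is fixed by the screen named in the remark. The step needs head-to-head regioselectivity, [4+2] over [2+2] and [4+4] periselectivity, and chemoselectivity against the indole 2,3-bond, the isolated vinyl groups and the product: the 1-aryl and 3-methyl groups both place the largest spin and orbital coefficient on the CH2 terminus, so that the leading bond gives two aryl-conjugated allyl fragments and only the six-ring closure avoids two adjacent quaternary carbons or a cisoid eight-membered ring, the tert-alkyl group at C3 blocks the indole 2,3-bond, the unconjugated vinyl groups are far harder to oxidise, and the styrene-type alkene of the product should be less easily oxidised than the diene of 9 and is shielded by the quaternary C6.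

**Compound list**

1 | 2-methylbut-3-en-2-ol | C=CC(C)(C)O | starting material
2 | lithium 2-methylbut-3-en-2-olate | C=CC(C)(C)[O-].[Li+] | intermediate
3 | tert-butyl (2-methylbut-3-en-2-yl) carbonate | C=CC(C)(C)OC(=O)OC(C)(C)C | intermediate
4 | 5-bromo-1H-indole | Brc1ccc2[nH]ccc2c1 | starting material
5 | potassium (5-bromoindol-1-yl)triethylborate | CC[B-](CC)(CC)n1ccc2cc(Br)ccc21.[K+] | intermediate
6 | 5-bromo-3-(2-methylbut-3-en-2-yl)-1H-indole | C=CC(C)(C)c1c[nH]c2ccc(Br)cc12 | intermediate
7 | 2-methylbut-1-en-3-yne | C=C(C)C#C | starting material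
8 | 4,4,5,5-tetramethyl-2-[(1E)-3-methylbuta-1,3-dien-1-yl]-1,3,2-dioxaborolane | C=C(C)/C=C/B1OC(C)(C)C(C)(C)O1 | intermediate
9 | 5-[(1E)-3-methylbuta-1,3-dien-1-yl]-3-(2-methylbut-3-en-2-yl)-1H-indole | C=CC(C)(C)c1c[nH]c2ccc(/C=C/C(C)=C)cc12 | intermediate
10 | 5-[(1R,6R)-3,6-dimethyl-6-{(E)-2-[3-(2-methylbut-3-en-2-yl)-1H-indol-5-yl]ethenyl}cyclohex-2-en-1-yl]-3-(2-methylbut-3-en-2-yl)-1H-indole | C=CC(C)(C)c1c[nH]c2ccc(/C=C/[C@@]3(C)CCC(C)=C[C@H]3c3ccc4[nH]cc(C(C)(C)C=C)c4c3)cc12 | target

Total step count: 5. Longest linear sequence: 4 (steps 1, 2, 4, 5).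

**Steps most likely to fail**

1. Step 5 (Proposed new method). What may go wrong: poor facial discrimination inside the ion pair, erosion of the endo preference, or hole transfer to the product followed by oligomerisation. The fallback uses known chemistry, sets out from 9 and comes back at 10.
   - N-protection of 9 (Boc2O, DMAP, MeCN) should give tert-butyl 5-[(1E)-3-methylbuta-1,3-dien-1-yl]-3-(2-methylbut-3-en-2-yl)indole-1-carboxylate F1.
   - A chiral Lewis acid-catalysed Diels–Alder reaction of F1 with 2-methylprop-2-enal (N-protonated B-(o-tolyl)oxazaborolidine of α,α-diphenylprolinol, Tf2NH, CH2Cl2, −78 °C; the catalyst enantiomer that leaves the Re face of C2 of the enal open), ortho-regioselective and endo in the formyl group, should give tert-butyl 5-[(1S,6S)-6-formyl-3,6-dimethylcyclohex-2-en-1-yl]-3-(2-methylbut-3-en-2-yl)indole-1-carboxylate F2.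
   - Takai olefination (CrCl2, CHI3, THF, 0 °C) should give tert-butyl 5-[(1R,6S)-6-[(E)-2-iodoethenyl]-3,6-dimethylcyclohex-2-en-1-yl]-3-(2-methylbut-3-en-2-yl)indole-1-carboxylate F3.
   - In parallel, Miyaura borylation of 6 (B2pin2, Pd(dppf)Cl2, KOAc, dioxane, 80 °C) should give 3-(2-methylbut-3-en-2-yl)-5-(4,4,5,5-tetramethyl-1,3,2-dioxaborolan-2-yl)-1H-indole F4.
   - Suzuki–Miyaura coupling of F3 with F4 (Pd(PPh3)4, K3PO4, THF/H2O, 40 °C) should give tert-butyl 5-[(1R,6R)-3,6-dimethyl-6-{(E)-2-[3-(2-methylbut-3-en-2-yl)-1H-indol-5-yl]ethenyl}cyclohex-2-en-1-yl]-3-(2-methylbut-3-en-2-yl)indole-1-carboxylate F5.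
   - NaOMe in MeOH/THF at rt should remove the Boc group to give 10.

2. Step 2. What may go wrong: attack through nitrogen or at the unsubstituted allyl terminus instead of C3 at the substituted terminus, or slow ionisation of the tertiary carbonate. The fallback sets out from 4 and comes back at 6.
   - Oxidation of 4 (I2, tert-butyl hydroperoxide, DMSO, 80 °C) should give 5-bromo-1H-indole-2,3-dione F6.
   - Barbier-type addition of prenyl bromide with indium powder (DMF/H2O, rt), which takes place at the γ carbon of the allyl metal, should give racemic 5-bromo-3-hydroxy-3-(2-methylbut-3-en-2-yl)-1,3-dihydro-2H-indol-2-one F7.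
   - LiAlH4 in THF should reduce the lactam and, with loss of the tertiary hydroxyl group on work-up, give the indole 6.

3. Step 4. What may go wrong: thermal, unselective [4+2] self-dimerisation or polymerisation of the diene during the coupling, and protodeboronation of 8. The fallback sets out from 6 (with 1) and comes back at 9.
   - Heck reaction of 6 with an excess of 1 (Pd(OAc)2, P(o-tol)3, Et3N, MeCN, 90 °C) should give (3E)-2-methyl-4-[3-(2-methylbut-3-en-2-yl)-1H-indol-5-yl]but-3-en-2-ol F8, which carries no diene while hot.
   - Dehydration with methyl N-(triethylammoniosulfonyl)carbamate in THF at rt (syn elimination towards a methyl group) should give 9 without acid or heat.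

**Further compounds**

F1 | step 5 | tert-butyl 5-[(1E)-3-methylbuta-1,3-dien-1-yl]-3-(2-methylbut-3-en-2-yl)indole-1-carboxylate | C=CC(C)(C)c1cn(C(=O)OC(C)(C)C)c2ccc(/C=C/C(C)=C)cc12
F2 | step 5 | tert-butyl 5-[(1S,6S)-6-formyl-3,6-dimethylcyclohex-2-en-1-yl]-3-(2-methylbut-3-en-2-yl)indole-1-carboxylate | O=C[C@@]1(C)CCC(C)=C[C@H]1c1ccc2c(c1)c(C(C)(C)C=C)cn2C(=O)OC(C)(C)C
F3 | step 5 | tert-butyl 5-[(1R,6S)-6-[(E)-2-iodoethenyl]-3,6-dimethylcyclohex-2-en-1-yl]-3-(2-methylbut-3-en-2-yl)indole-1-carboxylate | I/C=C/[C@@]1(C)CCC(C)=C[C@H]1c1ccc2c(c1)c(C(C)(C)C=C)cn2C(=O)OC(C)(C)C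
F4 | step 5 | 3-(2-methylbut-3-en-2-yl)-5-(4,4,5,5-tetramethyl-1,3,2-dioxaborolan-2-yl)-1H-indole | C=CC(C)(C)c1c[nH]c2ccc(B3OC(C)(C)C(C)(C)O3)cc12
F5 | step 5 | tert-butyl 5-[(1R,6R)-3,6-dimethyl-6-{(E)-2-[3-(2-methylbut-3-en-2-yl)-1H-indol-5-yl]ethenyl}cyclohex-2-en-1-yl]-3-(2-methylbut-3-en-2-yl)indole-1-carboxylate | C=CC(C)(C)c1c[nH]c2ccc(/C=C/[C@@]3(C)CCC(C)=C[C@H]3c3ccc4c(c3)c(C(C)(C)C=C)cn4C(=O)OC(C)(C)C)cc12
F6 | step 2 | 5-bromo-1H-indole-2,3-dione | O=C1Nc2ccc(Br)cc2C1=O
F7 | step 2 | 5-bromo-3-hydroxy-3-(2-methylbut-3-en-2-yl)-1,3-dihydro-2H-indol-2-one (racemic) | C=CC(C)(C)C1(O)C(=O)Nc2ccc(Br)cc21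
F8 | step 4 | (3E)-2-methyl-4-[3-(2-methylbut-3-en-2-yl)-1H-indol-5-yl]but-3-en-2-ol | C=CC(C)(C)c1c[nH]c2ccc(/C=C/C(C)(C)O)cc12
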